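**Plan**

1. Numbering of the target core (octahydronaphthalene): C1 quaternary, C2 CHMe, C3, C4, C4a ring-fusion CH, C5 CMe2, C6, C7, C8 (=CH), C8a; ring B = C1–C2–C3–C4–C4a–C8a, ring A = C4a–C5–C6–C7–C8–C8a; side chain C5′ (on C1) to C1′ (ester carbon).
2. Retrosynthetic cuts: the acetonide of the glyceryl ester; the side-chain bond C3′–C4′ (copper-catalysed conjugate addition to a crotonate); C1–C5′ (Claisen rearrangement, which also moves C8a=C1 to C8=C8a); in ring A the bonds C4a–C5 (radical ring closure) and C8–C8a (vinyllithium plus cyclobutanone).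
3. Forward order: ring B comes from cyclohexenone (C2 methyl first, then SPh and methyl on C1); a 2,2-dimethylcyclobutanol is attached at C8a; its four-membered ring C8–C7–C6–C5 grows to ring A by taking in C8a and C4a; then the C1 quaternary centre, the chain and the glycerol follow.
4. Enabling feature: in ring A the quaternary C5 (CMe2) is bonded to the ring-fusion methine C4a, and C8 is a CH on C8a. A C8 carbinol can therefore release C5 as a tertiary radical that returns to C4a of the ring B alkene C8a=C4a; a sulfonyl group on C1 then leaves and stores the unsaturation as the C8 enone, from which C1 and the C8=C8a alkene are built.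
5. Stereochemistry: C2 and C3′ from chiral copper catalysts; SPh on C1 from trans alkylation; C4a by radical attack anti to the sulfonyl group; C8–OH from the oxazaborolidine; C1 by suprafacial [3,3] transfer; the glycerol carbon from (S)-solketal.

Key step: step 7

Remark: 2,2-dimethylcyclobutan-1-one (8), the sulfonyl hydrazide and both antipodes of the chiral ligands are taken as purchasable; atom numbers in the Why lines are the core numbers defined in line 1.

**Route**

Step 1
Reactants: 1 cyclohex-2-en-1-one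
Product: 3 trimethyl{[(3R)-3-methylcyclohex-1-en-1-yl]oxy}silane, via methylzinc enolate 2 (not isolated)
Conditions: Me2Zn, Cu(OTf)2 (2 mol%), (R,S,S)-binaphthyl bis(1-phenylethyl)phosphoramidite (4 mol%; the antipode that delivers 3R), toluene, −30 °C; then TMSOTf, −30 °C → rt
Reagents that add atoms: dimethylzinc C[Zn]C; trimethylsilyl trifluoromethanesulfonate C[Si](C)(C)OS(=O)(=O)C(F)(F)F
Why: Copper-catalysed asymmetric conjugate addition of a dialkylzinc to a cyclic enone with silyl trapping of the zinc enolate; the chiral phosphoramidite selects the enone face and should set the methyl-bearing carbon (future C2) as R, and the trapping fixes the enol ether toward the neighbouring carbon (future C1).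

Step 2
Reactants: 3 trimethyl{[(3R)-3-methylcyclohex-1-en-1-yl]oxy}silane
Product: 4 (3R)-3-methyl-2-(phenylsulfanyl)cyclohexan-1-one
Conditions: PhSCl, CH2Cl2, −78 °C
Reagents that add atoms: benzenesulfenyl chloride ClSc1ccccc1
Why: Regiospecific α-sulfenylation of a silyl enol ether by a sulfenyl chloride; the epimer mixture at the sulfur-bearing carbon does not matter because that carbon is enolized again in step 3.

Step 3
Reactants: 4 (3R)-3-methyl-2-(phenylsulfanyl)cyclohexan-1-one
Product: 6 (2R,3R)-2,3-dimethyl-2-(phenylsulfanyl)cyclohexan-1-one, via sodium enolate 5 (not isolated)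
Conditions: NaH, THF, 0 °C; MeI, 0 °C → rt
Reagents that add atoms: iodomethane CI
Why: Enolate C-alkylation at the more acidic sulfur-bearing α-carbon; in the enolate the C3 methyl is pseudoaxial (allylic 1,2-strain with SPh) and MeI should enter anti to it, so the new methyl is trans and the phenylsulfanyl group cis to the C3 methyl.

Step 4
Reactants: 6 (2R,3R)-2,3-dimethyl-2-(phenylsulfanyl)cyclohexan-1-one
Product: 7 N'-[(2R,3R)-2,3-dimethyl-2-(phenylsulfanyl)cyclohexylidene]-2,4,6-tri(propan-2-yl)benzenesulfonohydrazide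
Conditions: 2,4,6-triisopropylbenzenesulfonyl hydrazide, HCl (cat.), MeCN, rt
Reagents that add atoms: 2,4,6-triisopropylbenzenesulfonyl hydrazide NNS(=O)(=O)c1c(C(C)C)cc(C(C)C)cc1C(C)C
Why: Acid-catalysed hydrazone formation from a ketone and an arylsulfonyl hydrazide; no stereocenter is touched.

Step 5
Reactants: 7 N'-[(2R,3R)-2,3-dimethyl-2-(phenylsulfanyl)cyclohexylidene]-2,4,6-tri(propan-2-yl)benzenesulfonohydrazide; 8 2,2-dimethylcyclobutan-1-one
Product: 10 1-[(5R,6R)-5,6-dimethyl-6-(phenylsulfanyl)cyclohex-1-en-1-yl]-2,2-dimethylcyclobutan-1-ol, via vinyllithium 9 (not isolated)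
Conditions: s-BuLi (2.2 equiv), TMEDA, THF, −78 → 0 °C; then 8, −78 °C
Reagents that add atoms: none
Why: Shapiro reaction: the hydrazone dianion can form only at the single α-CH2, loses sulfinate and N2 to give the vinyllithium, which adds to the strained and poorly enolizable cyclobutanone; the carbinol carbon forms as an epimer mixture that is erased in step 7.

Step 6
Reactants: 10 1-[(5R,6R)-5,6-dimethyl-6-(phenylsulfanyl)cyclohex-1-en-1-yl]-2,2-dimethylcyclobutan-1-ol
Product: 11 1-[(5R,6R)-6-(benzenesulfonyl)-5,6-dimethylcyclohex-1-en-1-yl]-2,2-dimethylcyclobutan-1-ol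
Conditions: m-CPBA (2.2 equiv), NaHCO3, CH2Cl2, −20 → 0 °C
Reagents that add atoms: 3-chloroperoxybenzoic acid OOC(=O)c1cccc(Cl)c1
Why: Peracid oxidation of a sulfide to the sulfone, which should be much faster than epoxidation of the hindered alkene; it turns the sulfur group into a leaving radical that cannot donate hydrogen atoms.

Step 7
Reactants: 11 1-[(5R,6R)-6-(benzenesulfonyl)-5,6-dimethylcyclohex-1-en-1-yl]-2,2-dimethylcyclobutan-1-ol
Product: 13 (4aS,7R)-4,4,7,8-tetramethyl-3,4,4a,5,6,7-hexahydronaphthalen-1(2H)-one, via tertiary alkyl radical 12 (not isolated)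
Conditions: [Ir(dF(CF3)ppy)2(5,5'-d(CF3)bpy)]PF6 (2 mol%), 2,4,6-collidine (2 equiv), CH2Cl2, blue LEDs, rt
Reagents that add atoms: none
Why: Proposed new method: the excited trivalent iridium complex and collidine take an electron and the hydroxyl proton in one step (proton-coupled electron transfer), and the cyclobutyloxy radical opens by strain-driven β-scission toward the CMe2 carbon to give tertiary radical 12, which faces an enone that carries an allylic sulfone. Radical 12 adds to the β-carbon of that enone (the former cyclohexene CH, future C4a) in a 6-endo-trig closure, so the four-membered ring C8–C7–C6–C5 becomes six-membered ring A by taking in C8a and C4a; the 5-exo alternative would hit the fully substituted α-carbon and give no stabilized radical. The α-keto radical at C8a then expels PhSO2• from C1 (addition–β-fragmentation, the SH2′ mode of allyl sulfones), which places the new double bond at C8a=C1 in conjugation with the C8 ketone, and divalent iridium reduces PhSO2• to sulfinate so that the cycle is redox-neutral. The closest known reactions are the photocatalytic ring expansion of 1-alkenylcycloalkanols to n+2 ketones through alkoxy radicals and radical allylation with 2-(sulfonylmethyl) enoates; a β-sulfonyl ketone formed by early reduction of the α-keto radical would lose sulfinate to collidine and reach the same enone. The new stereocenter C4a is controlled by the C1 sulfonyl group, which sits pseudoaxial (allylic 1,2-strain with the acyl-bearing carbon; the cis C2 methyl is then equatorial) and shields its face, so C5 should enter anti and H4a end up cis to the C2 methyl. The step needs scission toward CMe2 and not CH2 (secured by the tertiary radical), ring closure faster than hydrogen-atom capture (secured by the absence of thiol, the reason for sulfone over sulfide) and no epimerization at C2 (collidine is too weak a base to form the dienolate).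

Step 8
Reactants: 13 (4aS,7R)-4,4,7,8-tetramethyl-3,4,4a,5,6,7-hexahydronaphthalen-1(2H)-one
Product: 14 (1S,4aS,7R)-4,4,7,8-tetramethyl-1,2,3,4,4a,5,6,7-octahydronaphthalen-1-ol
Conditions: (R)-2-methyl-CBS-oxazaborolidine (0.5 equiv), catecholborane, toluene, −78 → −40 °C
Reagents that add atoms: none
Why: Corey–Bakshi–Shibata reduction; the catalyst binds the carbonyl lone pair on the CH2 side and should deliver hydride to the face anti to H4a, setting the carbinol as S (hydroxyl cis to H4a) under reagent control.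

Step 9
Reactants: 14 (1S,4aS,7R)-4,4,7,8-tetramethyl-1,2,3,4,4a,5,6,7-octahydronaphthalen-1-ol
Product: 16 ethyl 2-[(1R,2R,4aS)-1,2,5,5-tetramethyl-1,2,3,4,4a,5,6,7-octahydronaphthalen-1-yl]acetate, via ketene acetal 15 (not isolated)
Conditions: MeC(OEt)3, EtCO2H (cat.), 140 °C, removal of EtOH
Reagents that add atoms: triethyl orthoacetate CC(OCC)(OCC)OCC
Why: Johnson–Claisen rearrangement; the [3,3] shift is suprafacial, so the CH2CO2Et group arrives at C1 on the face that carried the oxygen, which sets the quaternary centre (acetate arm cis to H4a and to the C2 methyl) and moves the double bond to C8=C8a.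

Step 10
Reactants: 16 ethyl 2-[(1R,2R,4aS)-1,2,5,5-tetramethyl-1,2,3,4,4a,5,6,7-octahydronaphthalen-1-yl]acetate
Product: 17 2-[(1R,2R,4aS)-1,2,5,5-tetramethyl-1,2,3,4,4a,5,6,7-octahydronaphthalen-1-yl]ethan-1-ol
Conditions: LiAlH4, Et2O, 0 °C
Reagents that add atoms: none
Why: Hydride reduction of an ester to the primary alcohol; no stereocenter is affected.

Step 11
Reactants: 17 2-[(1R,2R,4aS)-1,2,5,5-tetramethyl-1,2,3,4,4a,5,6,7-octahydronaphthalen-1-yl]ethan-1-ol
Product: 18 (1R,2R,4aS)-1-(2-bromoethyl)-1,2,5,5-tetramethyl-1,2,3,4,4a,5,6,7-octahydronaphthalene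
Conditions: CBr4, PPh3, CH2Cl2, 0 °C
Reagents that add atoms: tetrabromomethane BrC(Br)(Br)Br
Why: Appel bromination of a primary alcohol under neutral conditions that leave the trisubstituted alkene alone.

Step 12
Reactants: 19 [(4S)-2,2-dimethyl-1,3-dioxolan-4-yl]methanol; 20 (2E)-but-2-enoic acid
Product: 21 [(4R)-2,2-dimethyl-1,3-dioxolan-4-yl]methyl (2E)-but-2-enoate
Conditions: DCC, DMAP (cat.), CH2Cl2, 0 °C → rt
Reagents that add atoms: none
Why: Steglich esterification; the dioxolane stereocenter is not involved (its descriptor changes from S to R only through the priority rules).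

Step 13
Reactants: 18 (1R,2R,4aS)-1-(2-bromoethyl)-1,2,5,5-tetramethyl-1,2,3,4,4a,5,6,7-octahydronaphthalene; 21 [(4R)-2,2-dimethyl-1,3-dioxolan-4-yl]methyl (2E)-but-2-enoate
Product: 23 [(4R)-2,2-dimethyl-1,3-dioxolan-4-yl]methyl (3R)-3-methyl-5-[(1R,2R,4aS)-1,2,5,5-tetramethyl-1,2,3,4,4a,5,6,7-octahydronaphthalen-1-yl]pentanoate, via alkylmagnesium bromide 22 (not isolated)
Conditions: Mg, Et2O, reflux; then slow addition to 21 (2 equiv), CuI (5 mol%), Tol-BINAP (7.5 mol%; the antipode that gives 3R), t-BuOMe, −40 °C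
Reagents that add atoms: none
Why: Copper-catalysed asymmetric conjugate addition of an alkylmagnesium bromide to an (E)-crotonate; the chiral diphosphine–copper complex selects the enoate face and should set the side-chain methyl stereocenter as 3R, independent of the remote stereocenters of both partners.

Step 14
Reactants: 23 [(4R)-2,2-dimethyl-1,3-dioxolan-4-yl]methyl (3R)-3-methyl-5-[(1R,2R,4aS)-1,2,5,5-tetramethyl-1,2,3,4,4a,5,6,7-octahydronaphthalen-1-yl]pentanoate
Product: 24 (2R)-2,3-dihydroxypropyl (3R)-3-methyl-5-[(1R,2R,4aS)-1,2,5,5-tetramethyl-1,2,3,4,4a,5,6,7-octahydronaphthalen-1-yl]pentanoate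
Conditions: AcOH/H2O (4:1), 40 °C
Reagents that add atoms: none
Why: Acid-catalysed acetonide hydrolysis under conditions expected to be too mild for acyl migration or alkene isomerization; the glycerol stereocenter is carried over from 19.

**Compound list**

1 | cyclohex-2-en-1-one | O=C1C=CCCC1 | starting material
2 | methylzinc (3R)-3-methylcyclohex-1-en-1-olate | C[C@@H]1CCCC(O[Zn]C)=C1 | intermediate
3 | trimethyl{[(3R)-3-methylcyclohex-1-en-1-yl]oxy}silane | C[C@@H]1CCCC(O[Si](C)(C)C)=C1 | intermediate
4 | (3R)-3-methyl-2-(phenylsulfanyl)cyclohexan-1-one (both C2 epimers) | C[C@@H]1CCCC(=O)C1Sc1ccccc1 | intermediate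
5 | sodium (3R)-3-methyl-2-(phenylsulfanyl)cyclohex-1-en-1-olate | C[C@@H]1CCCC([O-])=C1Sc1ccccc1.[Na+] | intermediate
6 | (2R,3R)-2,3-dimethyl-2-(phenylsulfanyl)cyclohexan-1-one | C[C@@H]1CCCC(=O)[C@]1(C)Sc1ccccc1 | intermediate
7 | N'-[(2R,3R)-2,3-dimethyl-2-(phenylsulfanyl)cyclohexylidene]-2,4,6-tri(propan-2-yl)benzenesulfonohydrazide | C[C@@H]1CCCC(=NNS(=O)(=O)c2c(C(C)C)cc(C(C)C)cc2C(C)C)[C@]1(C)Sc1ccccc1 | intermediate
8 | 2,2-dimethylcyclobutan-1-one | CC1(C)CCC1=O | starting material
9 | [(5R,6R)-5,6-dimethyl-6-(phenylsulfanyl)cyclohex-1-en-1-yl]lithium | C[C@@H]1CCC=C([Li])[C@]1(C)Sc1ccccc1 | intermediate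
10 | 1-[(5R,6R)-5,6-dimethyl-6-(phenylsulfanyl)cyclohex-1-en-1-yl]-2,2-dimethylcyclobutan-1-ol (both carbinol epimers) | C[C@@H]1CCC=C(C2(O)CCC2(C)C)[C@]1(C)Sc1ccccc1 | intermediate
11 | 1-[(5R,6R)-6-(benzenesulfonyl)-5,6-dimethylcyclohex-1-en-1-yl]-2,2-dimethylcyclobutan-1-ol (both carbinol epimers) | C[C@@H]1CCC=C(C2(O)CCC2(C)C)[C@]1(C)S(=O)(=O)c1ccccc1 | intermediate
12 | 5-[(5R,6R)-6-(benzenesulfonyl)-5,6-dimethylcyclohex-1-en-1-yl]-2-methyl-5-oxopentan-2-yl radical | C[C@@H]1CCC=C(C(=O)CC[C](C)C)[C@]1(C)S(=O)(=O)c1ccccc1 | intermediate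
13 | (4aS,7R)-4,4,7,8-tetramethyl-3,4,4a,5,6,7-hexahydronaphthalen-1(2H)-one | C[C@@H]1CC[C@@H]2C(=C1C)C(=O)CCC2(C)C | intermediate
14 | (1S,4aS,7R)-4,4,7,8-tetramethyl-1,2,3,4,4a,5,6,7-octahydronaphthalen-1-ol | C[C@@H]1CC[C@@H]2C(=C1C)[C@@H](O)CCC2(C)C | intermediate
15 | (1S,4aS,7R)-1-[(1-ethoxyethenyl)oxy]-4,4,7,8-tetramethyl-1,2,3,4,4a,5,6,7-octahydronaphthalene | C[C@@H]1CC[C@@H]2C(=C1C)[C@@H](OC(=C)OCC)CCC2(C)C | intermediate
16 | ethyl 2-[(1R,2R,4aS)-1,2,5,5-tetramethyl-1,2,3,4,4a,5,6,7-octahydronaphthalen-1-yl]acetate | CCOC(=O)C[C@@]1(C)C2=CCCC(C)(C)[C@@H]2CC[C@H]1C | intermediate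
17 | 2-[(1R,2R,4aS)-1,2,5,5-tetramethyl-1,2,3,4,4a,5,6,7-octahydronaphthalen-1-yl]ethan-1-ol | OCC[C@@]1(C)C2=CCCC(C)(C)[C@@H]2CC[C@H]1C | intermediate
18 | (1R,2R,4aS)-1-(2-bromoethyl)-1,2,5,5-tetramethyl-1,2,3,4,4a,5,6,7-octahydronaphthalene | BrCC[C@@]1(C)C2=CCCC(C)(C)[C@@H]2CC[C@H]1C | intermediate
19 | [(4S)-2,2-dimethyl-1,3-dioxolan-4-yl]methanol ((S)-solketal) | OC[C@H]1COC(C)(C)O1 | starting material
20 | (2E)-but-2-enoic acid | C/C=C/C(=O)O | starting material
21 | [(4R)-2,2-dimethyl-1,3-dioxolan-4-yl]methyl (2E)-but-2-enoate | C/C=C/C(=O)OC[C@H]1COC(C)(C)O1 | intermediate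
22 | {2-[(1R,2R,4aS)-1,2,5,5-tetramethyl-1,2,3,4,4a,5,6,7-octahydronaphthalen-1-yl]ethyl}magnesium bromide | Br[Mg]CC[C@@]1(C)C2=CCCC(C)(C)[C@@H]2CC[C@H]1C | intermediate
23 | [(4R)-2,2-dimethyl-1,3-dioxolan-4-yl]methyl (3R)-3-methyl-5-[(1R,2R,4aS)-1,2,5,5-tetramethyl-1,2,3,4,4a,5,6,7-octahydronaphthalen-1-yl]pentanoate | C[C@H](CC[C@@]1(C)C2=CCCC(C)(C)[C@@H]2CC[C@H]1C)CC(=O)OC[C@H]1COC(C)(C)O1 | intermediate
24 | (2R)-2,3-dihydroxypropyl (3R)-3-methyl-5-[(1R,2R,4aS)-1,2,5,5-tetramethyl-1,2,3,4,4a,5,6,7-octahydronaphthalen-1-yl]pentanoate | C[C@H](CC[C@@]1(C)C2=CCCC(C)(C)[C@@H]2CC[C@H]1C)CC(=O)OC[C@H](O)CO | target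

**Count**

Total steps: 14. Longest linear sequence: 13 steps (steps 1–11, 13 and 14); step 12 is the side branch.

**Steps most likely to fail**

Step 7 (the step under the label "Proposed new method:"). The tertiary radical may be captured before ring closure, the sulfinate that builds up may quench the excited photocatalyst, or the radical may attack syn to the sulfonyl group and give the C4a epimer. The fallback makes the same radical from a carbon–bromine bond with tin hydride, which is known chemistry. It sets out from hydrazone 7: vinyllithium 9, generated as in step 5, is acylated at −78 °C with 4-bromo-N-methoxy-N,4-dimethylpentanamide to give 4-bromo-1-[(5R,6R)-5,6-dimethyl-6-(phenylsulfanyl)cyclohex-1-en-1-yl]-4-methylpentan-1-one F1. Oxidation with m-CPBA gives 1-[(5R,6R)-6-(benzenesulfonyl)-5,6-dimethylcyclohex-1-en-1-yl]-4-bromo-4-methylpentan-1-one F2. Slow addition of Bu3SnH with AIBN in benzene at 80 °C should then give the 6-endo radical cyclization with loss of the sulfonyl radical, and the route is rejoined at enone 13.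

Step 5. Thiophenoxide may be lost from the hydrazone anion before the second deprotonation (azoalkene formation), or the hindered vinyllithium may take a proton from ketone 8 instead of adding. The fallback makes the vinyl metal without a hydrazone. It sets out from ketone 6: KHMDS and PhNTf2 at −78 °C give (5R,6R)-5,6-dimethyl-6-(phenylsulfanyl)cyclohex-1-en-1-yl trifluoromethanesulfonate F3 (only one enolization direction exists). Pd(PPh3)4, Me3SnSnMe3 and LiCl in THF give trimethyl[(5R,6R)-5,6-dimethyl-6-(phenylsulfanyl)cyclohex-1-en-1-yl]stannane F4. Tin–lithium exchange with MeLi at −78 °C, then anhydrous CeCl3 and ketone 8, should give cyclobutanol 10, where the route is rejoined.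

Step 9. The hindered allylic alcohol may dehydrate to a diene under the acidic hot conditions, or the [3,3] shift may be too slow at the fully substituted alkene carbon. The fallback builds C1 by conjugate addition and skips step 8. It sets out from enone 13: vinylmagnesium bromide with CuBr·SMe2 in THF at −40 °C should add axially to C1 (syn to H4a), and the enolate is trapped in the same flask with N-(5-chloropyridin-2-yl)triflimide to give (4aS,7R,8R)-8-ethenyl-4,4,7,8-tetramethyl-2,3,4,4a,5,6,7,8-octahydronaphthalen-1-yl trifluoromethanesulfonate F5. Pd(OAc)2, PPh3, Bu3N and HCO2H in DMF at 60 °C reduce the triflate to (1R,2R,4aS)-1-ethenyl-1,2,5,5-tetramethyl-1,2,3,4,4a,5,6,7-octahydronaphthalene F6. Hydroboration of the vinyl group only with 9-BBN, then NaOH/H2O2, gives alcohol 17, where the route is rejoined.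

**Further compounds**

F1 | step 7 | 4-bromo-1-[(5R,6R)-5,6-dimethyl-6-(phenylsulfanyl)cyclohex-1-en-1-yl]-4-methylpentan-1-one | C[C@@H]1CCC=C(C(=O)CCC(C)(C)Br)[C@]1(C)Sc1ccccc1
F2 | step 7 | 1-[(5R,6R)-6-(benzenesulfonyl)-5,6-dimethylcyclohex-1-en-1-yl]-4-bromo-4-methylpentan-1-one | C[C@@H]1CCC=C(C(=O)CCC(C)(C)Br)[C@]1(C)S(=O)(=O)c1ccccc1
F3 | step 5 | (5R,6R)-5,6-dimethyl-6-(phenylsulfanyl)cyclohex-1-en-1-yl trifluoromethanesulfonate | C[C@@H]1CCC=C(OS(=O)(=O)C(F)(F)F)[C@]1(C)Sc1ccccc1
F4 | step 5 | trimethyl[(5R,6R)-5,6-dimethyl-6-(phenylsulfanyl)cyclohex-1-en-1-yl]stannane | C[C@@H]1CCC=C([Sn](C)(C)C)[C@]1(C)Sc1ccccc1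
F5 | step 9 | (4aS,7R,8R)-8-ethenyl-4,4,7,8-tetramethyl-2,3,4,4a,5,6,7,8-octahydronaphthalen-1-yl trifluoromethanesulfonate | C=C[C@@]1(C)C2=C(OS(=O)(=O)C(F)(F)F)CCC(C)(C)[C@@H]2CC[C@H]1C
F6 | step 9 | (1R,2R,4aS)-1-ethenyl-1,2,5,5-tetramethyl-1,2,3,4,4a,5,6,7-octahydronaphthalene | C=C[C@@]1(C)C2=CCCC(C)(C)[C@@H]2CC[C@H]1C
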